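**Retrosynthetic overview**

1. Sceptrin (25) ⇐ tetraamine 23 + two 4-bromo-2-(trichloroacetyl)pyrroles (24); the amide bonds are made last, the pyrrole rings are bought.
2. 23 ⇐ C2-symmetric bis(sulfamoylimidazolyl) diester 14: esters become CH2NH2 arms, and both imidazole C2–N bonds come from one double lithiation–azidation.
3. 14 ⇐ all-trans keto diester 10: the acetyl group is grown into the second imidazole ring.
4. 10 ⇐ cis cyclobutane 9 ⇐ pyrrolidine 7 by excision of the ring nitrogen. The strategy rests on the cyclobutane bond C1–C2, which joins the ring carbon bearing a 2-aminoimidazole (C1) to the neighbouring ring carbon bearing a CH2NHCO-pyrrole arm (C2); this is the bond formed.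
5. 7 ⇐ asymmetric silver-catalysed [3+2] of imine 5 (imidazole-4-carbaldehyde + glycine ester) with methyl (E)-4-oxopent-2-enoate. Ring order: first imidazole (bought), pyrrolidine, cyclobutane, second imidazole.

Key step: step 4

Assumption: (S)-QUINAP is taken to give the (2R,3R,4R,5S) adduct 7; if the sense of induction proves opposite, (R)-QUINAP is used with no other change.

**Route**

Step 1
Reactants: 1 1H-imidazole-4-carbaldehyde; 2 dimethylsulfamoyl chloride
Product: 3 4-formyl-N,N-dimethyl-1H-imidazole-1-sulfonamide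
Conditions: Et3N, CH2Cl2, 0 °C → rt
Reagents that add atoms: none
Why: N-sulfamoylation of the imidazole under basic conditions, in which the sulfamoyl group should settle on the nitrogen remote from the formyl group to give the 1,4-isomer.

Step 2
Reactants: 3 4-formyl-N,N-dimethyl-1H-imidazole-1-sulfonamide; 4 glycine methyl ester hydrochloride
Product: 5 methyl N-{(E)-[1-(dimethylsulfamoyl)-1H-imidazol-4-yl]methylidene}glycinate
Conditions: Et3N, 4 Å MS, CH2Cl2, rt; used crude
Reagents that add atoms: none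
Why: Imine condensation (Schiff base formation) of a heteroaromatic aldehyde with the liberated amino ester, driven by removal of water.

Step 3
Reactants: 5 methyl N-{(E)-[1-(dimethylsulfamoyl)-1H-imidazol-4-yl]methylidene}glycinate; 6 methyl (E)-4-oxopent-2-enoate
Product: 7 dimethyl (2R,3R,4R,5S)-4-acetyl-5-[1-(dimethylsulfamoyl)-1H-imidazol-4-yl]pyrrolidine-2,3-dicarboxylate
Conditions: AgOAc (5 mol %), (S)-QUINAP (5.5 mol %), iPr2NEt (10 mol %), THF, −45 °C
Reagents that add atoms: none
Why: Catalytic asymmetric 1,3-dipolar cycloaddition of a silver-bound N,O-chelated azomethine ylide (Michael then Mannich): the glycine carbon should attack the alkene carbon β to the more activating ketone so that the acetyl group ends next to the imidazolyl carbon, the W-shaped ylide makes C2 and C5 cis, the ligand-bound silver blocks one ylide face and so fixes C5 (S) and C2 (R), endo approach of the acetyl group sets C4 and the E-alkene places C3 trans to C4; only the regiochemistry and the C5 configuration must be right, because C2, C3 and C4 are re-set in step 5.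

Step 4
Reactants: 7 dimethyl (2R,3R,4R,5S)-4-acetyl-5-[1-(dimethylsulfamoyl)-1H-imidazol-4-yl]pyrrolidine-2,3-dicarboxylate
Product: 9 dimethyl (1R,2R,3S,4R)-3-acetyl-4-[1-(dimethylsulfamoyl)-1H-imidazol-4-yl]cyclobutane-1,2-dicarboxylate, via isodiazene 8 (not isolated)
Conditions: PhI(OH)OTs (2.5 equiv), NH2CO2NH4 (8 equiv), CF3CH2OH, 80 °C
Reagents that add atoms: none
Why: Ammonia released from the carbamate is oxidised by PhI(OH)OTs to an electrophilic iodonitrene, which aminates the only nucleophilic nitrogen (the ring NH; the sulfamoylated imidazole nitrogen is too electron-poor) and, after a second oxidation, gives isodiazene 8. Loss of N2 from 8 leaves a singlet 1,4-biradical whose termini are stabilised by the imidazolyl ring and by the ester, and radical–radical recombination forms the bond between the imidazolyl carbon and the glycine-derived carbon, so the four-membered ring closes by 1,4-biradical collapse and not by a polar cyclisation. The closest known reaction type is the iodonitrene-mediated, stereoretentive contraction of NH-pyrrolidines to cyclobutanes, a relative of thermal N2 extrusion from the 1,1-diazenes of N-aminopyrrolidines. No stereocentre is created: the two former α-carbons keep their configuration because collapse of the caged singlet biradical should be faster than rotation about the bonds to the two untouched ring carbons. The selectivity needed is recombination over β-scission into two alkenes and over bond rotation, and it is favoured by both termini being secondary, stabilised and held close by the intact C3–C4 bond, with the hydrogen-bonding solvent as cage. Only retention at the imidazolyl carbon is essential, since the other three centres are corrected in step 5.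

Step 5
Reactants: 9 dimethyl (1R,2R,3S,4R)-3-acetyl-4-[1-(dimethylsulfamoyl)-1H-imidazol-4-yl]cyclobutane-1,2-dicarboxylate
Product: 10 dimethyl (1S,2S,3R,4R)-3-acetyl-4-[1-(dimethylsulfamoyl)-1H-imidazol-4-yl]cyclobutane-1,2-dicarboxylate (all-trans)
Conditions: NaOMe (0.5 equiv), MeOH, rt → 40 °C
Reagents that add atoms: none
Why: Base-mediated thermodynamic epimerisation through the ketone and ester enolates: the imidazolyl carbon carries no acidifying group and keeps its configuration, while the three carbonyl-bearing carbons should invert until every vicinal pair is trans, which defines the single all-trans isomer; the ring C–C bonds lie orthogonal to the enolate π system, which disfavours retro-Michael ring opening.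

Step 6
Reactants: 10 dimethyl (1S,2S,3R,4R)-3-acetyl-4-[1-(dimethylsulfamoyl)-1H-imidazol-4-yl]cyclobutane-1,2-dicarboxylate
Product: 11 dimethyl (1S,2S,3R,4R)-3-(chloroacetyl)-4-[1-(dimethylsulfamoyl)-1H-imidazol-4-yl]cyclobutane-1,2-dicarboxylate
Conditions: BnNMe3ICl2 (2.2 equiv), THF, 60 °C
Reagents that add atoms: benzyltrimethylammonium dichloroiodate, C[N+](C)(C)Cc1ccccc1.Cl[I-]Cl
Why: Electrophilic α-halogenation of a methyl ketone through its enol, which should occur at the methyl group because the alternative enol would need a double bond exocyclic to the cyclobutane at a hindered tertiary carbon; the esters and the electron-poor sulfamoylimidazole are inert and the ring stereocentres are already at equilibrium.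

Step 7
Reactants: 11 dimethyl (1S,2S,3R,4R)-3-(chloroacetyl)-4-[1-(dimethylsulfamoyl)-1H-imidazol-4-yl]cyclobutane-1,2-dicarboxylate
Product: 12 dimethyl (1S,2S,3R,4R)-3-[(diformylamino)acetyl]-4-[1-(dimethylsulfamoyl)-1H-imidazol-4-yl]cyclobutane-1,2-dicarboxylate
Conditions: NaN(CHO)2, MeCN, 40 °C
Reagents that add atoms: sodium diformylamide, [Na+].O=C[N-]C=O
Why: SN2 displacement of an α-chloroketone by a non-basic Gabriel-type nitrogen nucleophile, which should outrun any alkylation of the weakly nucleophilic sulfamoylimidazole nitrogen.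

Step 8
Reactants: 12 dimethyl (1S,2S,3R,4R)-3-[(diformylamino)acetyl]-4-[1-(dimethylsulfamoyl)-1H-imidazol-4-yl]cyclobutane-1,2-dicarboxylate
Product: 13 dimethyl (1S,2S,3R,4R)-3-(1H-imidazol-4-yl)-4-[1-(dimethylsulfamoyl)-1H-imidazol-4-yl]cyclobutane-1,2-dicarboxylate
Conditions: NH4OAc (15 equiv), AcOH, 100 °C
Reagents that add atoms: ammonium acetate, CC(=O)[O-].[NH4+]
Why: Cyclocondensation of an α-acylamino ketone with ammonia (imidazole synthesis): one formyl group is shed, ammonia condenses with the ketone and the new nitrogen closes onto the remaining formamide carbon with loss of water to give the five-membered aromatic ring, with no stereocentre involved.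

Step 9
Reactants: 13 dimethyl (1S,2S,3R,4R)-3-(1H-imidazol-4-yl)-4-[1-(dimethylsulfamoyl)-1H-imidazol-4-yl]cyclobutane-1,2-dicarboxylate; 2 dimethylsulfamoyl chloride
Product: 14 dimethyl (1S,2S,3R,4R)-3,4-bis[1-(dimethylsulfamoyl)-1H-imidazol-4-yl]cyclobutane-1,2-dicarboxylate
Conditions: Et3N, CH2Cl2, rt
Reagents that add atoms: none
Why: N-sulfamoylation at the less hindered ring nitrogen (1,4-isomer) as in step 1, which should make the molecule C2-symmetric and would also restore any sulfamoyl group lost from the first imidazole in step 8.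

Step 10
Reactants: 14 dimethyl (1S,2S,3R,4R)-3,4-bis[1-(dimethylsulfamoyl)-1H-imidazol-4-yl]cyclobutane-1,2-dicarboxylate
Product: 15 4,4'-[(1R,2R,3S,4S)-3,4-bis(hydroxymethyl)cyclobutane-1,2-diyl]bis(N,N-dimethyl-1H-imidazole-1-sulfonamide)
Conditions: iBu2AlH (5 equiv), CH2Cl2, −78 → 0 °C; Rochelle salt work-up
Reagents that add atoms: none
Why: Hydride reduction of both esters to primary alcohols, which the sulfamoyl groups should tolerate at low temperature and which removes the last epimerisable centres.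

Step 11
Reactants: 15 4,4'-[(1R,2R,3S,4S)-3,4-bis(hydroxymethyl)cyclobutane-1,2-diyl]bis(N,N-dimethyl-1H-imidazole-1-sulfonamide)
Product: 16 4,4'-[(1R,2R,3S,4S)-3,4-bis({[tert-butyl(dimethyl)silyl]oxy}methyl)cyclobutane-1,2-diyl]bis(N,N-dimethyl-1H-imidazole-1-sulfonamide)
Conditions: TBSCl, imidazole, DMF, rt
Reagents that add atoms: tert-butyldimethylsilyl chloride, CC(C)(C)[Si](C)(C)Cl
Why: Silyl ether protection of the two primary alcohols so that no acidic proton or electrophile interferes with the organolithium step.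

Step 12
Reactants: 16 4,4'-[(1R,2R,3S,4S)-3,4-bis({[tert-butyl(dimethyl)silyl]oxy}methyl)cyclobutane-1,2-diyl]bis(N,N-dimethyl-1H-imidazole-1-sulfonamide)
Product: 18 4,4'-[(1R,2R,3S,4S)-3,4-bis({[tert-butyl(dimethyl)silyl]oxy}methyl)cyclobutane-1,2-diyl]bis(2-azido-N,N-dimethyl-1H-imidazole-1-sulfonamide), via dilithio species 17 (not isolated)
Conditions: n-BuLi (2.4 equiv), THF, −78 °C; then TsN3 (2.6 equiv), −78 °C → rt
Reagents that add atoms: p-toluenesulfonyl azide, Cc1ccc(cc1)S(=O)(=O)N=[N+]=[N-]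
Why: Directed C2-lithiation of N-sulfamoylimidazoles (the C–H between the two nitrogens is the most acidic and the sulfamoyl group directs the base) followed by electrophilic azide transfer, in which each triazenyl anion expels sulfinate to leave the 2-azide.

Step 13
Reactants: 18 4,4'-[(1R,2R,3S,4S)-3,4-bis({[tert-butyl(dimethyl)silyl]oxy}methyl)cyclobutane-1,2-diyl]bis(2-azido-N,N-dimethyl-1H-imidazole-1-sulfonamide)
Product: 19 4,4'-[(1R,2R,3S,4S)-3,4-bis(hydroxymethyl)cyclobutane-1,2-diyl]bis(2-azido-N,N-dimethyl-1H-imidazole-1-sulfonamide)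
Conditions: CSA (0.2 equiv), MeOH/CH2Cl2, 0 °C → rt
Reagents that add atoms: none
Why: Acid-catalysed methanolysis of primary silyl ethers, chosen over fluoride so that the sulfamoyl groups and the azides are not exposed to a basic nucleophile.

Step 14
Reactants: 19 4,4'-[(1R,2R,3S,4S)-3,4-bis(hydroxymethyl)cyclobutane-1,2-diyl]bis(2-azido-N,N-dimethyl-1H-imidazole-1-sulfonamide)
Product: 20 {(1S,2S,3R,4R)-3,4-bis[2-azido-1-(dimethylsulfamoyl)-1H-imidazol-4-yl]cyclobutane-1,2-diyl}bis(methylene) dimethanesulfonate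
Conditions: MsCl, Et3N, CH2Cl2, 0 °C
Reagents that add atoms: methanesulfonyl chloride, CS(=O)(=O)Cl
Why: O-sulfonylation of the primary alcohols, done while the imidazoles are deactivated by both the sulfamoyl and the azido group so that their ring nitrogen cannot alkylate intramolecularly.

Step 15
Reactants: 20 {(1S,2S,3R,4R)-3,4-bis[2-azido-1-(dimethylsulfamoyl)-1H-imidazol-4-yl]cyclobutane-1,2-diyl}bis(methylene) dimethanesulfonate
Product: 22 4,4'-[(1S,2S,3R,4R)-3,4-bis(aminomethyl)cyclobutane-1,2-diyl]bis(2-amino-N,N-dimethyl-1H-imidazole-1-sulfonamide), via tetraazide 21 (not isolated)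
Conditions: NaN3, DMF, 50 °C; extraction into EtOAc (not concentrated); then H2 (1 atm), Pd/C, MeOH, rt
Reagents that add atoms: sodium azide, [Na+].[N-]=[N+]=[N-]
Why: SN2 displacement of the primary mesylates by azide followed by catalytic hydrogenation of all four azides to amines, the nitrogen-rich tetraazide being kept in solution and reduced at once for safety.

Step 16
Reactants: 22 4,4'-[(1S,2S,3R,4R)-3,4-bis(aminomethyl)cyclobutane-1,2-diyl]bis(2-amino-N,N-dimethyl-1H-imidazole-1-sulfonamide)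
Product: 23 4,4'-[(1S,2S,3R,4R)-3,4-bis(aminomethyl)cyclobutane-1,2-diyl]bis(1H-imidazol-2-amine) tetrahydrochloride
Conditions: 4 M HCl, MeOH/H2O, 65 °C; evaporation
Reagents that add atoms: hydrogen chloride, Cl
Why: Acid hydrolysis of the N-sulfamoyl protecting groups, carried out before the acid-sensitive acylpyrrole amides exist, which should leave the tetraamine as its hydrochloride.

Step 17
Reactants: 23 4,4'-[(1S,2S,3R,4R)-3,4-bis(aminomethyl)cyclobutane-1,2-diyl]bis(1H-imidazol-2-amine) tetrahydrochloride; 24 4-bromo-2-(trichloroacetyl)-1H-pyrrole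
Product: 25 sceptrin
Conditions: 24 (2.1 equiv), iPr2NEt, DMF, rt; reversed-phase purification, free base
Reagents that add atoms: none
Why: Amide formation by haloform-type acyl transfer from a trichloromethyl ketone, which should be selective for the two primary alkylamines over the guanidine-like 2-aminoimidazoles and touches no stereocentre.

**Compound list**

1 | 1H-imidazole-4-carbaldehyde | O=Cc1c[nH]cn1 | starting material
2 | dimethylsulfamoyl chloride | CN(C)S(=O)(=O)Cl | starting material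
3 | 4-formyl-N,N-dimethyl-1H-imidazole-1-sulfonamide | CN(C)S(=O)(=O)n1cnc(C=O)c1 | intermediate
4 | glycine methyl ester hydrochloride | COC(=O)CN.Cl | starting material
5 | methyl N-{(E)-[1-(dimethylsulfamoyl)-1H-imidazol-4-yl]methylidene}glycinate | COC(=O)C/N=C/c1cn(cn1)S(=O)(=O)N(C)C | intermediate
6 | methyl (E)-4-oxopent-2-enoate | COC(=O)/C=C/C(C)=O | starting material
7 | dimethyl (2R,3R,4R,5S)-4-acetyl-5-[1-(dimethylsulfamoyl)-1H-imidazol-4-yl]pyrrolidine-2,3-dicarboxylate | CN(C)S(=O)(=O)n1cnc(c1)[C@H]1N[C@@H](C(=O)OC)[C@H](C(=O)OC)[C@H]1C(C)=O | intermediate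
8 | isodiazene (1,1-diazene) of 7 | CN(C)S(=O)(=O)n1cnc(c1)[C@H]1[N+](=[N-])[C@@H](C(=O)OC)[C@H](C(=O)OC)[C@H]1C(C)=O | intermediate
9 | dimethyl (1R,2R,3S,4R)-3-acetyl-4-[1-(dimethylsulfamoyl)-1H-imidazol-4-yl]cyclobutane-1,2-dicarboxylate | CN(C)S(=O)(=O)n1cnc(c1)[C@H]1[C@@H](C(=O)OC)[C@H](C(=O)OC)[C@H]1C(C)=O | intermediate
10 | dimethyl (1S,2S,3R,4R)-3-acetyl-4-[1-(dimethylsulfamoyl)-1H-imidazol-4-yl]cyclobutane-1,2-dicarboxylate | CN(C)S(=O)(=O)n1cnc(c1)[C@H]1[C@H](C(=O)OC)[C@@H](C(=O)OC)[C@@H]1C(C)=O | intermediate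
11 | dimethyl (1S,2S,3R,4R)-3-(chloroacetyl)-4-[1-(dimethylsulfamoyl)-1H-imidazol-4-yl]cyclobutane-1,2-dicarboxylate | CN(C)S(=O)(=O)n1cnc(c1)[C@H]1[C@H](C(=O)OC)[C@@H](C(=O)OC)[C@@H]1C(=O)CCl | intermediate
12 | dimethyl (1S,2S,3R,4R)-3-[(diformylamino)acetyl]-4-[1-(dimethylsulfamoyl)-1H-imidazol-4-yl]cyclobutane-1,2-dicarboxylate | CN(C)S(=O)(=O)n1cnc(c1)[C@H]1[C@H](C(=O)OC)[C@@H](C(=O)OC)[C@@H]1C(=O)CN(C=O)C=O | intermediate
13 | dimethyl (1S,2S,3R,4R)-3-(1H-imidazol-4-yl)-4-[1-(dimethylsulfamoyl)-1H-imidazol-4-yl]cyclobutane-1,2-dicarboxylate | CN(C)S(=O)(=O)n1cnc(c1)[C@H]1[C@H](C(=O)OC)[C@@H](C(=O)OC)[C@@H]1c1c[nH]cn1 | intermediate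
14 | dimethyl (1S,2S,3R,4R)-3,4-bis[1-(dimethylsulfamoyl)-1H-imidazol-4-yl]cyclobutane-1,2-dicarboxylate | CN(C)S(=O)(=O)n1cnc(c1)[C@H]1[C@H](C(=O)OC)[C@@H](C(=O)OC)[C@@H]1c1cn(cn1)S(=O)(=O)N(C)C | intermediate
15 | 4,4'-[(1R,2R,3S,4S)-3,4-bis(hydroxymethyl)cyclobutane-1,2-diyl]bis(N,N-dimethyl-1H-imidazole-1-sulfonamide) | CN(C)S(=O)(=O)n1cnc(c1)[C@H]1[C@H](CO)[C@@H](CO)[C@@H]1c1cn(cn1)S(=O)(=O)N(C)C | intermediate
16 | 4,4'-[(1R,2R,3S,4S)-3,4-bis({[tert-butyl(dimethyl)silyl]oxy}methyl)cyclobutane-1,2-diyl]bis(N,N-dimethyl-1H-imidazole-1-sulfonamide) | CN(C)S(=O)(=O)n1cnc(c1)[C@H]1[C@H](CO[Si](C)(C)C(C)(C)C)[C@@H](CO[Si](C)(C)C(C)(C)C)[C@@H]1c1cn(cn1)S(=O)(=O)N(C)C | intermediate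
17 | 2,2'-dilithio derivative of 16 | CN(C)S(=O)(=O)n1c([Li])nc(c1)[C@H]1[C@H](CO[Si](C)(C)C(C)(C)C)[C@@H](CO[Si](C)(C)C(C)(C)C)[C@@H]1c1cn(c([Li])n1)S(=O)(=O)N(C)C | intermediate
18 | 4,4'-[(1R,2R,3S,4S)-3,4-bis({[tert-butyl(dimethyl)silyl]oxy}methyl)cyclobutane-1,2-diyl]bis(2-azido-N,N-dimethyl-1H-imidazole-1-sulfonamide) | CN(C)S(=O)(=O)n1c(N=[N+]=[N-])nc(c1)[C@H]1[C@H](CO[Si](C)(C)C(C)(C)C)[C@@H](CO[Si](C)(C)C(C)(C)C)[C@@H]1c1cn(c(N=[N+]=[N-])n1)S(=O)(=O)N(C)C | intermediate
19 | 4,4'-[(1R,2R,3S,4S)-3,4-bis(hydroxymethyl)cyclobutane-1,2-diyl]bis(2-azido-N,N-dimethyl-1H-imidazole-1-sulfonamide) | CN(C)S(=O)(=O)n1c(N=[N+]=[N-])nc(c1)[C@H]1[C@H](CO)[C@@H](CO)[C@@H]1c1cn(c(N=[N+]=[N-])n1)S(=O)(=O)N(C)C | intermediate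
20 | {(1S,2S,3R,4R)-3,4-bis[2-azido-1-(dimethylsulfamoyl)-1H-imidazol-4-yl]cyclobutane-1,2-diyl}bis(methylene) dimethanesulfonate | CN(C)S(=O)(=O)n1c(N=[N+]=[N-])nc(c1)[C@H]1[C@H](COS(C)(=O)=O)[C@@H](COS(C)(=O)=O)[C@@H]1c1cn(c(N=[N+]=[N-])n1)S(=O)(=O)N(C)C | intermediate
21 | 4,4'-[(1S,2S,3R,4R)-3,4-bis(azidomethyl)cyclobutane-1,2-diyl]bis(2-azido-N,N-dimethyl-1H-imidazole-1-sulfonamide) | CN(C)S(=O)(=O)n1c(N=[N+]=[N-])nc(c1)[C@H]1[C@H](CN=[N+]=[N-])[C@@H](CN=[N+]=[N-])[C@@H]1c1cn(c(N=[N+]=[N-])n1)S(=O)(=O)N(C)C | intermediate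
22 | 4,4'-[(1S,2S,3R,4R)-3,4-bis(aminomethyl)cyclobutane-1,2-diyl]bis(2-amino-N,N-dimethyl-1H-imidazole-1-sulfonamide) | CN(C)S(=O)(=O)n1c(N)nc(c1)[C@H]1[C@H](CN)[C@@H](CN)[C@@H]1c1cn(c(N)n1)S(=O)(=O)N(C)C | intermediate
23 | 4,4'-[(1S,2S,3R,4R)-3,4-bis(aminomethyl)cyclobutane-1,2-diyl]bis(1H-imidazol-2-amine) tetrahydrochloride | Nc1ncc([C@H]2[C@H](CN)[C@@H](CN)[C@@H]2c2cnc(N)[nH]2)[nH]1.Cl.Cl.Cl.Cl | intermediate
24 | 4-bromo-2-(trichloroacetyl)-1H-pyrrole | O=C(c1cc(Br)c[nH]1)C(Cl)(Cl)Cl | starting material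
25 | sceptrin, N,N'-{[(1R,2R,3S,4S)-3,4-bis(2-amino-1H-imidazol-4-yl)cyclobutane-1,2-diyl]bis(methylene)}bis(4-bromo-1H-pyrrole-2-carboxamide) | Nc1ncc([C@H]2[C@H](CNC(=O)c3cc(Br)c[nH]3)[C@@H](CNC(=O)c3cc(Br)c[nH]3)[C@@H]2c2cnc(N)[nH]2)[nH]1 | target

**Step count and risks**

Total steps: 17. Longest linear sequence: 17 steps (1 → 25); the route is fully linear.

Steps most likely to fail:

1. Step 4 (ring contraction). The trivalent iodine oxidant may attack the enolisable methyl ketone, and the 1,4-biradical may undergo β-scission into two alkenes or rotate before closure, eroding yield and enantiopurity. Fallback, from 7 back to 9: the isodiazene is made without any oxidant by treating 7 with N-(benzyloxy)-N-(pivaloyloxy)-4-(trifluoromethyl)benzamide in THF at 45 °C. The ring nitrogen displaces pivalate at the amide nitrogen to give the N-(benzyloxy)-N-(pyrrolidin-1-yl)benzamide F1, which should rearrange by migration of the benzyloxy group to the carbonyl carbon, releasing the same isodiazene 8, which loses N2 at the lower temperature and closes to 9.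

2. Step 5 (three-centre epimerisation). Equilibration may stall before all three centres have inverted, the acetyl methyl group may undergo Claisen condensation onto an ester that is transiently cis to it, or methoxide may strip the sulfamoyl group. Fallback, from 5 and 6 back to 10: the cycloaddition is run with an exo-selective monovalent copper catalyst (CuOAc with ClickFerrophos, antipode chosen to keep the 5S configuration) to give the exo adduct dimethyl (2R,3S,4S,5S)-4-acetyl-5-[1-(dimethylsulfamoyl)-1H-imidazol-4-yl]pyrrolidine-2,3-dicarboxylate F2. Contraction under the conditions of step 4 passes through its isodiazene F3 to the cyclobutane F4, in which the acetyl group is already trans to its neighbours. Only the ester carbon next to the imidazolyl carbon must then invert, so a brief treatment with catalytic NaOMe at 0 °C should give 10 without ever populating an isomer that has the acetyl group cis to an ester.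

3. Step 12 (double lithiation–azidation). Metalation may stop at the mono-lithio stage, deprotonation may compete at C5, or the triazenyl anions may fail to release sulfinate, giving mixtures of mono- and bis-azides. Fallback, from 15 back to 23, by azo coupling in place of organolithium chemistry: 15 is mesylated to the dimesylate F5 and treated with NaN3 to give the diazide F6, and the sulfamoyl groups are removed with hot aqueous HCl to give the NH-imidazole diazide F7. Coupling with 4-methylbenzenediazonium tetrafluoroborate in aqueous Na2CO3 at 0 °C should occur mainly at C2 of each imidazole to give the bis(arylazo) compound F8. Hydrogenation (H2, PtO2, HCl/MeOH) cleaves both azo groups to the 2-amino groups and reduces both azides, delivering 23.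

Further compounds
F1 | step 4 | N-(benzyloxy)-N-{(2S,3R,4R,5R)-3-acetyl-2-[1-(dimethylsulfamoyl)-1H-imidazol-4-yl]-4,5-bis(methoxycarbonyl)pyrrolidin-1-yl}-4-(trifluoromethyl)benzamide | CN(C)S(=O)(=O)n1cnc(c1)[C@H]1N(N(OCc2ccccc2)C(=O)c2ccc(cc2)C(F)(F)F)[C@@H](C(=O)OC)[C@H](C(=O)OC)[C@H]1C(C)=O
F2 | step 5 | dimethyl (2R,3S,4S,5S)-4-acetyl-5-[1-(dimethylsulfamoyl)-1H-imidazol-4-yl]pyrrolidine-2,3-dicarboxylate | CN(C)S(=O)(=O)n1cnc(c1)[C@H]1N[C@@H](C(=O)OC)[C@@H](C(=O)OC)[C@@H]1C(C)=O
F3 | step 5 | isodiazene (1,1-diazene) of F2 | CN(C)S(=O)(=O)n1cnc(c1)[C@H]1[N+](=[N-])[C@@H](C(=O)OC)[C@@H](C(=O)OC)[C@@H]1C(C)=O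
F4 | step 5 | dimethyl (1R,2S,3R,4R)-3-acetyl-4-[1-(dimethylsulfamoyl)-1H-imidazol-4-yl]cyclobutane-1,2-dicarboxylate | CN(C)S(=O)(=O)n1cnc(c1)[C@H]1[C@@H](C(=O)OC)[C@@H](C(=O)OC)[C@@H]1C(C)=O
F5 | step 12 | {(1S,2S,3R,4R)-3,4-bis[1-(dimethylsulfamoyl)-1H-imidazol-4-yl]cyclobutane-1,2-diyl}bis(methylene) dimethanesulfonate | CN(C)S(=O)(=O)n1cnc(c1)[C@H]1[C@H](COS(C)(=O)=O)[C@@H](COS(C)(=O)=O)[C@@H]1c1cn(cn1)S(=O)(=O)N(C)C
F6 | step 12 | 4,4'-[(1S,2S,3R,4R)-3,4-bis(azidomethyl)cyclobutane-1,2-diyl]bis(N,N-dimethyl-1H-imidazole-1-sulfonamide) | CN(C)S(=O)(=O)n1cnc(c1)[C@H]1[C@H](CN=[N+]=[N-])[C@@H](CN=[N+]=[N-])[C@@H]1c1cn(cn1)S(=O)(=O)N(C)C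
F7 | step 12 | 4,4'-[(1S,2S,3R,4R)-3,4-bis(azidomethyl)cyclobutane-1,2-diyl]bis(1H-imidazole) | c1nc(c[nH]1)[C@H]1[C@H](CN=[N+]=[N-])[C@@H](CN=[N+]=[N-])[C@@H]1c1c[nH]cn1
F8 | step 12 | 4,4'-[(1S,2S,3R,4R)-3,4-bis(azidomethyl)cyclobutane-1,2-diyl]bis{2-[(E)-(4-methylphenyl)diazenyl]-1H-imidazole} | Cc1ccc(cc1)/N=N/c1nc(c[nH]1)[C@H]1[C@H](CN=[N+]=[N-])[C@@H](CN=[N+]=[N-])[C@@H]1c1c[nH]c(n1)/N=N/c1ccc(C)cc1
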